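**Retrosynthetic overview**
1. Pyrrole 12 ⇒ O-vinyl oxime 8: N1–C5 closes by condensation and C3–C4 forms by [3,3] shift. The bond made deliberately is the oxime O–C(vinyl) bond, from oxime 6 and vinyl acetate 7.
2. Oxime 6 ⇒ 2-docosylacetoacetate 3 by deacylative nitrosation, with the C=N nitrogen coming from tert-butyl nitrite 4.
3. Keto ester 3 ⇒ methyl acetoacetate 2 + 1-bromodocosane 1.
4. Ring order: the pyrrole is the only ring and is closed in the last step.

Assumption: the target (C27H49NO2, henicosyl = C21) has no stereocentre, so there is no enantiomer to control; oxime and alkene geometries in intermediates are inconsequential mixtures.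

**Step 1**
Reactants: 1 1-bromodocosane; 2 methyl acetoacetate (1.5 equiv)
Product: 3 methyl 2-acetyltetracosanoate
Conditions: K2CO3 (1.2 equiv), KI (10 mol %), DMF, 70 °C
Reagents that add atoms: none
Why: Acetoacetic ester C-alkylation of a stabilised enolate with an unhindered primary halide (Finkelstein-assisted SN2), where excess 2 suppresses dialkylation and the racemic C2 centre is erased in step 2.

**Step 2**
Reactants: 3 methyl 2-acetyltetracosanoate; 4 tert-butyl nitrite (1.3 equiv)
Product: 6 methyl 2-(hydroxyimino)tetracosanoate, via nitroso keto ester 5 (not isolated)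
Conditions: NaOMe (1.1 equiv), THF–MeOH, 0 °C → rt; then 1 M HCl work-up
Reagents that add atoms: none
Why: Deacylative nitrosation (Japp–Klingemann-type retro-Claisen): the enolate of 3 is C-nitrosated, methoxide then cleaves the more electrophilic acetyl group as methyl acetate, leaving the oximate of the α-oximino ester, and methoxide cannot scramble the methyl ester.

**Step 3**
Reactants: 6 methyl 2-(hydroxyimino)tetracosanoate; 7 vinyl acetate (3 equiv)
Product: 12 methyl 3-henicosyl-1H-pyrrole-2-carboxylate, via O-vinyl oxime 8 (not isolated), via N-vinyloxy enamine 9 (not isolated), via imino aldehyde 10 (not isolated), via hydroxypyrroline 11 (not isolated)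
Conditions: [Ir(cod)Cl]2 (2 mol %), Na2CO3 (1.0 equiv), PhMe, 100 °C, sealed tube, Ar
Reagents that add atoms: none
Why: Proposed new method: Ir(I)-catalysed transfer vinylation of an oxime O–H from vinyl acetate (the Ir-oximate adds across coordinated vinyl acetate and β-acetoxy elimination releases 8; closest known reaction is Ir-catalysed transfer vinylation of alcohols and phenols of similar acidity with vinyl acetate), run at a temperature where the Trofimov-type cascade follows on its own: ester-assisted tautomerisation to 9, [3,3]-sigmatropic shift with cleavage of the weak N–O bond to 10, 5-exo attack of N on the aldehyde forming the N1–C5 bond (11), and Paal–Knorr-type dehydration to the aromatic pyrrole, with regiochemistry fixed because only C3 of 6 can enolise.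

**Compound list**
1 | 1-bromodocosane | CCCCCCCCCCCCCCCCCCCCCCBr | starting material
2 | methyl acetoacetate | CC(=O)CC(=O)OC | starting material
3 | methyl 2-acetyltetracosanoate (racemic) | CCCCCCCCCCCCCCCCCCCCCCC(C(C)=O)C(=O)OC | intermediate
4 | tert-butyl nitrite | CC(C)(C)ON=O | starting material
5 | methyl 2-acetyl-2-nitrosotetracosanoate (nitroso keto ester, racemic, not isolated) | CCCCCCCCCCCCCCCCCCCCCCC(N=O)(C(C)=O)C(=O)OC | intermediate
6 | methyl 2-(hydroxyimino)tetracosanoate (E/Z mixture) | CCCCCCCCCCCCCCCCCCCCCCC(=NO)C(=O)OC | intermediate
7 | vinyl acetate | C=COC(C)=O | starting material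
8 | methyl 2-[(ethenyloxy)imino]tetracosanoate (O-vinyl oxime, not isolated) | CCCCCCCCCCCCCCCCCCCCCCC(=NOC=C)C(=O)OC | intermediate
9 | methyl 2-[(ethenyloxy)amino]tetracos-2-enoate (N-vinyloxy enamine, not isolated) | CCCCCCCCCCCCCCCCCCCCCC=C(NOC=C)C(=O)OC | intermediate
10 | methyl 2-imino-3-(2-oxoethyl)tetracosanoate (imino aldehyde, racemic, not isolated) | CCCCCCCCCCCCCCCCCCCCCC(CC=O)C(=N)C(=O)OC | intermediate
11 | methyl 4-henicosyl-2-hydroxy-3,4-dihydro-2H-pyrrole-5-carboxylate (hydroxypyrroline, diastereomer mixture, not isolated) | CCCCCCCCCCCCCCCCCCCCCC1CC(O)N=C1C(=O)OC | intermediate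
12 | methyl 3-henicosyl-1H-pyrrole-2-carboxylate | CCCCCCCCCCCCCCCCCCCCCc1cc[nH]c1C(=O)OC | target

**Totals**
Total step count: 3. Longest linear sequence: 3.

**Steps most likely to fail**

Step 3 (the proposed new step). The N,O-chelating oximate may sequester iridium, vinyl acetate may O-acetylate instead of O-vinylate, and excess donor may N-vinylate the product. The fallback uses known chemistry, sets out from 6 and comes back to the route at 8. O-Alkylation of 6 with excess 1,2-dibromoethane (K2CO3, DMF, rt) gives methyl 2-[(2-bromoethoxy)imino]tetracosanoate F1. E2 dehydrobromination (t-BuOK, THF, 0 °C, short contact time) gives O-vinyl oxime 8, this time isolated. Heating 8 in o-xylene at 130 °C then runs the same thermal [3,3]/cyclodehydration to 12 without any metal.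

Step 2. Risks are competing attack at the ester instead of the acetyl group, loss of volatile methyl nitrite formed by exchange, and poor solubility of the C22 chain at 0 °C. The fallback sets out from 1 and comes back at 6. Magnesium in THF converts 1 into docosylmagnesium bromide F2. Inverse addition of F2 to dimethyl oxalate (2 equiv, THF, −78 → −40 °C) gives methyl 2-oxotetracosanoate F3. Condensation of F3 with hydroxylamine hydrochloride and NaOAc in MeOH–THF gives 6, so the nitrogen is introduced by oxime condensation and not by nitrosation.

Step 1. Risks are dialkylation, some O-alkylation and sluggish SN2 of the waxy bromide. The fallback sets out from 1 and comes back at 3. Ganem oxidation of 1 (trimethylamine N-oxide, DMSO, 50 °C) gives docosanal F4. Knoevenagel condensation of F4 with 2 (piperidinium acetate cat., EtOH–CH2Cl2) gives methyl 2-acetyltetracos-2-enoate F5, which is reduced in the same pot by Hantzsch ester (conjugate transfer hydrogenation) to 3; this reductive alkylation cannot over-alkylate.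

**Further compounds**
F1 | step 3 | methyl 2-[(2-bromoethoxy)imino]tetracosanoate | CCCCCCCCCCCCCCCCCCCCCCC(=NOCCBr)C(=O)OC
F2 | step 2 | docosylmagnesium bromide | CCCCCCCCCCCCCCCCCCCCCC[Mg]Br
F3 | step 2 | methyl 2-oxotetracosanoate | CCCCCCCCCCCCCCCCCCCCCCC(=O)C(=O)OC
F4 | step 1 | docosanal | CCCCCCCCCCCCCCCCCCCCCC=O
F5 | step 1 | methyl 2-acetyltetracos-2-enoate (E/Z mixture) | CCCCCCCCCCCCCCCCCCCCCC=C(C(C)=O)C(=O)OC
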